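Target ⇒ (last step, acid) its tris-MOM/TBS-protected form. Rings A and B are bought as phloroglucinol and 4-hydroxy-2-methoxybenzaldehyde. Ring C is the only ring formed, and it is formed last.
Ring C ⇒ O1–C2 and C4–C4a are cut together. This gives an O1,C4a-dilithiated ring A fragment (C,O-1,3-bisnucleophile) and the (E)-cinnamoyl N-methoxy-N-methylamide of ring B (C4 acyl / C2 Michael 1,3-biselectrophile). Fragment union, C-acylation and catalyst-controlled 6-endo-trig oxa-Michael closure run in one flask and set C2.
Enabling feature: in ring A, O1 lies between C8 (blocked by the C10 chain) and C4a. With O5 and O7 masked, O1–H is the only free phenol and C4a its only open ortho carbon, so only the 8-substituted ring C can form. The O5 substituent ortho to the new C4 carbonyl twists the aroyl group and makes closure favourable.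
Ring A fragment ⇒ lithiated symmetric tris-MOM phloroglucinol + cis-α-prenyl-β-methyl-γ-butyrolactone. The resulting ketone on C8 singles out O1 (chelation-controlled loss of one MOM group) and is then deleted through an o-quinone methide. Iodine then marks C4a.
Side chain ⇒ C3'' is bought as (R)-β-methyl-γ-butyrolactone. C2'' is relayed from it in the temporary lactone ring (trans prenylation, then kinetic protonation to cis).

Key step: step 12

Numbering remark: O1, C2, C3, C4, C4a, C5–C8, C8a are flavanone positions. C1''–C4'' are the butyl chain on C8 (C1'' benzylic CH2, C2'' bears prenyl, C3'' bears CH3, C4'' is CH2OH).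
Assumption: the cinchona thiourea is used as the pseudoenantiomer that places the C2 substituent as in 2S-flavanones. The sense of induction is fixed by a test.

Step 1
Reactants: 1 (R)-4-methyldihydrofuran-2(3H)-one; 2 1-bromo-3-methylbut-2-ene (prenyl bromide)
Product: 4 (3R,4R)-4-methyl-3-(3-methylbut-2-en-1-yl)dihydrofuran-2(3H)-one (trans), via lithium enolate 3 (not isolated)
Conditions: LDA, THF, −78 °C; 2, −78 → −30 °C
Reagents that add atoms: none
Why: Substrate-controlled enolate alkylation of a β-substituted γ-butyrolactone takes place anti to the C4 methyl group, so the prenyl group enters trans; this step installs the carbon chain, and the C3 configuration is corrected in step 2.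

Step 2
Reactants: 4 (3R,4R)-4-methyl-3-(3-methylbut-2-en-1-yl)dihydrofuran-2(3H)-one
Product: 6 (3S,4R)-4-methyl-3-(3-methylbut-2-en-1-yl)dihydrofuran-2(3H)-one (cis), via lithium enolate 5 (not isolated)
Conditions: LDA, THF, −78 °C; then 2,6-di-tert-butyl-4-methylphenol (3 equiv), −78 °C
Reagents that add atoms: none
Why: Deprotonation erases C3, and diastereoselective kinetic protonation of the planar enolate by a bulky phenol again occurs anti to the C4 methyl group, which now places the prenyl group on the methyl side and sets C3 (the later C2'') as the contra-thermodynamic cis isomer.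

Step 3
Reactants: 7 phloroglucinol (benzene-1,3,5-triol)
Product: 8 1,3,5-tris(methoxymethoxy)benzene
Conditions: NaH, MOMCl, DMF, 0 °C → rt
Reagents that add atoms: chloromethyl methyl ether (MOMCl), COCCl
Why: Williamson-type O-alkylation of the three phenoxides gives a symmetric arene whose MOM groups later direct the lithiation.

Step 4
Reactants: 8 1,3,5-tris(methoxymethoxy)benzene; 6 (3S,4R)-4-methyl-3-(3-methylbut-2-en-1-yl)dihydrofuran-2(3H)-one
Product: 10 (2S,3R)-4-hydroxy-3-methyl-2-(3-methylbut-2-en-1-yl)-1-[2,4,6-tris(methoxymethoxy)phenyl]butan-1-one, via aryllithium 9 (not isolated)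
Conditions: n-BuLi, THF, 0 °C; 6, −78 → −30 °C; sat. aq NH4Cl
Reagents that add atoms: none
Why: Directed ortho-lithiation between two MOM ethers (all three ring positions are equivalent) gives 9, and addition of this hindered aryllithium to the lactone carbonyl stops after one addition because the lactolate persists at low temperature (aryllithium–lactone ketone synthesis); no stereocentre is formed, and the centre next to the new ketone is kept by the low temperature and the buffered quench.

Step 5
Reactants: 10 (2S,3R)-4-hydroxy-3-methyl-2-(3-methylbut-2-en-1-yl)-1-[2,4,6-tris(methoxymethoxy)phenyl]butan-1-one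
Product: 11 (2S,3R)-4-(tert-butyldimethylsilyloxy)-3-methyl-2-(3-methylbut-2-en-1-yl)-1-[2,4,6-tris(methoxymethoxy)phenyl]butan-1-one
Conditions: TBSCl, imidazole, DMF, rt
Reagents that add atoms: tert-butyldimethylsilyl chloride (TBSCl), CC(C)(C)[Si](C)(C)Cl
Why: Standard silylation of the primary alcohol traps the open hydroxy ketone form and masks C4''–OH for the organolithium and acylation steps that follow.

Step 6
Reactants: 11 (2S,3R)-4-(tert-butyldimethylsilyloxy)-3-methyl-2-(3-methylbut-2-en-1-yl)-1-[2,4,6-tris(methoxymethoxy)phenyl]butan-1-one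
Product: 12 (2S,3R)-4-(tert-butyldimethylsilyloxy)-1-[2-hydroxy-4,6-bis(methoxymethoxy)phenyl]-3-methyl-2-(3-methylbut-2-en-1-yl)butan-1-one
Conditions: MgBr2·OEt2, n-BuSH, Et2O, 0 °C → rt
Reagents that add atoms: none
Why: Mg(II) chelated between the ketone oxygen and an ortho MOM oxygen activates that acetal for transfer to the thiol (chelation-assisted MOM cleavage); the two ortho MOM groups are equivalent by rotation of the ring, the magnesium phenoxide chelate formed after the first cleavage protects the second, and the para MOM group is not activated, so this step singles out the future O1.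

Step 7
Reactants: 12 (2S,3R)-4-(tert-butyldimethylsilyloxy)-1-[2-hydroxy-4,6-bis(methoxymethoxy)phenyl]-3-methyl-2-(3-methylbut-2-en-1-yl)butan-1-one
Product: 13 2-[(2S,3R)-4-(tert-butyldimethylsilyloxy)-3-methyl-2-(3-methylbut-2-en-1-yl)butanoyl]-3,5-bis(methoxymethoxy)phenyl ethyl carbonate
Conditions: ClCO2Et, Et3N, THF, 0 °C
Reagents that add atoms: ethyl chloroformate, CCOC(=O)Cl
Why: O-acylation of the only free phenoxide with a chloroformate installs the leaving group needed for the reductive removal of the ketone oxygen.

Step 8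
Reactants: 13 2-[(2S,3R)-4-(tert-butyldimethylsilyloxy)-3-methyl-2-(3-methylbut-2-en-1-yl)butanoyl]-3,5-bis(methoxymethoxy)phenyl ethyl carbonate
Product: 15 2-[(2R,3R)-4-(tert-butyldimethylsilyloxy)-3-methyl-2-(3-methylbut-2-en-1-yl)butyl]-3,5-bis(methoxymethoxy)phenol, via o-quinone methide 14 (not isolated)
Conditions: NaBH4 (excess), THF/H2O, 0 °C → rt
Reagents that add atoms: none
Why: Borohydride reduces the ketone, the ethoxycarbonyl group moves to the benzylic alkoxide and is expelled by the phenoxide to give 14, which takes up a second hydride at the exocyclic carbon (reductive deoxygenation of o-acylphenols through their aryl carbonates); C1'' becomes CH2, and C2'' is not touched and is no longer epimerisable afterwards.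

Step 9
Reactants: 15 2-[(2R,3R)-4-(tert-butyldimethylsilyloxy)-3-methyl-2-(3-methylbut-2-en-1-yl)butyl]-3,5-bis(methoxymethoxy)phenol
Product: 16 2-[(2R,3R)-4-(tert-butyldimethylsilyloxy)-3-methyl-2-(3-methylbut-2-en-1-yl)butyl]-6-iodo-3,5-bis(methoxymethoxy)phenol
Conditions: I2 (1.0 equiv), NaHCO3, THF/H2O, 0 °C
Reagents that add atoms: iodine, II
Why: In this electrophilic aromatic iodination of the phenoxide the ring is far more nucleophilic than the trisubstituted alkene, and the carbon ortho to the free OH is less crowded than the carbon between the two MOM ethers, so iodine should enter at the future C4a.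

Step 10
Reactants: 17 4-hydroxy-2-methoxybenzaldehyde
Product: 18 2-methoxy-4-(methoxymethoxy)benzaldehyde
Conditions: MOMCl, i-Pr2NEt, CH2Cl2, 0 °C → rt
Reagents that add atoms: chloromethyl methyl ether (MOMCl), COCCl
Why: O-alkylation of the acidic para-formyl phenol masks the 4'-OH with the same acid-labile group as used on ring A.

Step 11
Reactants: 18 2-methoxy-4-(methoxymethoxy)benzaldehyde; 19 diethyl {2-[methoxy(methyl)amino]-2-oxoethyl}phosphonate
Product: 20 (E)-N-methoxy-3-[2-methoxy-4-(methoxymethoxy)phenyl]-N-methylacrylamide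
Conditions: NaH, THF, 0 °C → rt
Reagents that add atoms: none
Why: The Horner–Wadsworth–Emmons olefination of an aromatic aldehyde with a stabilised phosphonate gives the E-alkene and delivers C2, C3 and C4 already at the right oxidation level.

Step 12
Reactants: 16 2-[(2R,3R)-4-(tert-butyldimethylsilyloxy)-3-methyl-2-(3-methylbut-2-en-1-yl)butyl]-6-iodo-3,5-bis(methoxymethoxy)phenol; 20 (E)-N-methoxy-3-[2-methoxy-4-(methoxymethoxy)phenyl]-N-methylacrylamide
Product: 24 (2S)-8-[(2R,3R)-4-(tert-butyldimethylsilyloxy)-3-methyl-2-(3-methylbut-2-en-1-yl)butyl]-2-[2-methoxy-4-(methoxymethoxy)phenyl]-5,7-bis(methoxymethoxy)chroman-4-one, via dilithio arene 21 (not isolated), via tetrahedral adduct 22 (not isolated), via chalcone 23 (not isolated)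
Conditions: t-BuLi (3.1 equiv), PhMe/Et2O, −78 °C; 20, −78 → −20 °C; AcOH (2.1 equiv), −78 °C → rt; quinine- or quinidine-derived (9-amino-9-deoxy-epi) 3,5-bis(trifluoromethyl)phenyl thiourea (15 mol %, pseudoenantiomer that gives the 2S-flavanone), rt
Reagents that add atoms: none
Why: t-BuLi removes the O1 proton and exchanges the iodine, and the hard aryl carbanion of dianion 21 adds 1,2 to the chelating amide 20 (Weinreb ketone synthesis with an o-lithiophenoxide, the closest known reaction type for the C–C bond); adduct 22 survives until the acetic acid quench, so neither a second addition nor an anionic ring closure can occur, and its collapse delivers the C4–C4a bond as 2'-hydroxychalcone 23. The bifunctional cinchona thiourea then closes ring C through O1–C2 by a 6-endo-trig intramolecular oxa-Michael addition, the known organocatalytic (chalcone-isomerase-like) cyclisation of 2'-hydroxychalcones and of o-enoylphenols of the phloroglucinol series. C2 is the only new stereocentre and is controlled by the catalyst: the thiourea binds the C4 carbonyl, the quinuclidine nitrogen takes the O1 proton, and O1 is delivered to the Si face of C2, which gives 2S; the remote side-chain centres should have little say. Site selectivity is built into the substrate: iodine marks C4a, O1–H is the only free phenol, C8 is blocked, and the masked O5 cannot close to the 6-substituted isomer. The two oxygen substituents ortho to the C4 carbonyl twist the aroyl group out of conjugation, which favours the closed form and slows the reverse reaction that would erode C2. Since the side chain is enantiopure, any 2R product is a diastereomer and can be removed by chromatography.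

Step 13
Reactants: 24 (2S)-8-[(2R,3R)-4-(tert-butyldimethylsilyloxy)-3-methyl-2-(3-methylbut-2-en-1-yl)butyl]-2-[2-methoxy-4-(methoxymethoxy)phenyl]-5,7-bis(methoxymethoxy)chroman-4-one
Product: 25 (2S)-5,7-dihydroxy-8-[(2R,3R)-4-hydroxy-3-methyl-2-(3-methylbut-2-en-1-yl)butyl]-2-(4-hydroxy-2-methoxyphenyl)chroman-4-one (target)
Conditions: aq HCl (catalytic), MeOH, rt → 40 °C
Reagents that add atoms: none
Why: Acid-catalysed acetal exchange and desilylation in methanol free all four hydroxyl groups in one step; acid is chosen because base would open ring C reversibly, which would epimerise C2 and, once O5 is free, scramble the 8- and 6-substituted isomers, whereas the remote trisubstituted alkene has no hydroxyl group within reach for a favourable ring closure.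

Compound list
1 | (R)-4-methyldihydrofuran-2(3H)-one [(R)-β-methyl-γ-butyrolactone] | O=C1C[C@@H](C)CO1 | starting material
2 | 1-bromo-3-methylbut-2-ene (prenyl bromide) | CC(C)=CCBr | starting material
3 | lithium enolate of 1 | [Li]OC1=C[C@@H](C)CO1 | intermediate
4 | (3R,4R)-4-methyl-3-(3-methylbut-2-en-1-yl)dihydrofuran-2(3H)-one (trans) | O=C1[C@H](CC=C(C)C)[C@@H](C)CO1 | intermediate
5 | lithium enolate of 4 | [Li]OC1=C(CC=C(C)C)[C@@H](C)CO1 | intermediate
6 | (3S,4R)-4-methyl-3-(3-methylbut-2-en-1-yl)dihydrofuran-2(3H)-one (cis) | O=C1[C@@H](CC=C(C)C)[C@@H](C)CO1 | intermediate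
7 | phloroglucinol | Oc1cc(O)cc(O)c1 | starting material
8 | 1,3,5-tris(methoxymethoxy)benzene | COCOc1cc(OCOC)cc(OCOC)c1 | intermediate
9 | 2,4,6-tris(methoxymethoxy)phenyllithium | [Li]c1c(OCOC)cc(OCOC)cc1OCOC | intermediate
10 | (2S,3R)-4-hydroxy-3-methyl-2-(3-methylbut-2-en-1-yl)-1-[2,4,6-tris(methoxymethoxy)phenyl]butan-1-one | COCOc1cc(OCOC)c(C(=O)[C@@H](CC=C(C)C)[C@@H](C)CO)c(OCOC)c1 | intermediate
11 | TBS ether of 10 | COCOc1cc(OCOC)c(C(=O)[C@@H](CC=C(C)C)[C@@H](C)CO[Si](C)(C)C(C)(C)C)c(OCOC)c1 | intermediate
12 | (2S,3R)-4-(tert-butyldimethylsilyloxy)-1-[2-hydroxy-4,6-bis(methoxymethoxy)phenyl]-3-methyl-2-(3-methylbut-2-en-1-yl)butan-1-one | COCOc1cc(O)c(C(=O)[C@@H](CC=C(C)C)[C@@H](C)CO[Si](C)(C)C(C)(C)C)c(OCOC)c1 | intermediate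
13 | aryl ethyl carbonate of 12 | CCOC(=O)Oc1cc(OCOC)cc(OCOC)c1C(=O)[C@@H](CC=C(C)C)[C@@H](C)CO[Si](C)(C)C(C)(C)C | intermediate
14 | o-quinone methide (6-alkylidene-3,5-bis(methoxymethoxy)cyclohexa-2,4-dien-1-one) | O=C1C=C(OCOC)C=C(OCOC)C1=C[C@@H](CC=C(C)C)[C@@H](C)CO[Si](C)(C)C(C)(C)C | intermediate
15 | 2-[(2R,3R)-4-(tert-butyldimethylsilyloxy)-3-methyl-2-(3-methylbut-2-en-1-yl)butyl]-3,5-bis(methoxymethoxy)phenol | COCOc1cc(O)c(C[C@@H](CC=C(C)C)[C@@H](C)CO[Si](C)(C)C(C)(C)C)c(OCOC)c1 | intermediate
16 | 6-iodo derivative of 15 | Oc1c(I)c(OCOC)cc(OCOC)c1C[C@@H](CC=C(C)C)[C@@H](C)CO[Si](C)(C)C(C)(C)C | intermediate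
17 | 4-hydroxy-2-methoxybenzaldehyde | COc1cc(O)ccc1C=O | starting material
18 | 2-methoxy-4-(methoxymethoxy)benzaldehyde | COCOc1ccc(C=O)c(OC)c1 | intermediate
19 | diethyl {2-[methoxy(methyl)amino]-2-oxoethyl}phosphonate | CCOP(=O)(CC(=O)N(C)OC)OCC | starting material
20 | (E)-N-methoxy-3-[2-methoxy-4-(methoxymethoxy)phenyl]-N-methylacrylamide | COCOc1ccc(/C=C/C(=O)N(C)OC)c(OC)c1 | intermediate
21 | O,C-dilithiated arene from 16 (lithium 2-lithiophenoxide) | [Li]Oc1c([Li])c(OCOC)cc(OCOC)c1C[C@@H](CC=C(C)C)[C@@H](C)CO[Si](C)(C)C(C)(C)C | intermediate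
22 | dilithium tetrahedral adduct of 21 and 20 | COc1cc(OCOC)ccc1/C=C/C(O[Li])(N(C)OC)c1c(O[Li])c(C[C@@H](CC=C(C)C)[C@@H](C)CO[Si](C)(C)C(C)(C)C)c(OCOC)cc1OCOC | intermediate
23 | (E)-1-{3-[(2R,3R)-4-(tert-butyldimethylsilyloxy)-3-methyl-2-(3-methylbut-2-en-1-yl)butyl]-2-hydroxy-4,6-bis(methoxymethoxy)phenyl}-3-[2-methoxy-4-(methoxymethoxy)phenyl]prop-2-en-1-one | COc1cc(OCOC)ccc1/C=C/C(=O)c1c(O)c(C[C@@H](CC=C(C)C)[C@@H](C)CO[Si](C)(C)C(C)(C)C)c(OCOC)cc1OCOC | intermediate
24 | (2S)-8-[(2R,3R)-4-(tert-butyldimethylsilyloxy)-3-methyl-2-(3-methylbut-2-en-1-yl)butyl]-2-[2-methoxy-4-(methoxymethoxy)phenyl]-5,7-bis(methoxymethoxy)chroman-4-one | COc1cc(OCOC)ccc1[C@@H]1CC(=O)c2c(OCOC)cc(OCOC)c(C[C@@H](CC=C(C)C)[C@@H](C)CO[Si](C)(C)C(C)(C)C)c2O1 | intermediate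
25 | (2S)-5,7-dihydroxy-8-[(2R,3R)-4-hydroxy-3-methyl-2-(3-methylbut-2-en-1-yl)butyl]-2-(4-hydroxy-2-methoxyphenyl)chroman-4-one | COc1cc(O)ccc1[C@@H]1CC(=O)c2c(O)cc(O)c(C[C@@H](CC=C(C)C)[C@@H](C)CO)c2O1 | target

Total step count: 13. Longest linear sequence: 10 steps (1, 2, 4–9, 12, 13).

Steps most likely to fail

**Step 12.**
- What may go wrong: the ring closure may be sluggish and poorly face-selective, because the two donor groups of ring B lower the electrophilicity of C2.
- The salts left from the coupling stage may also open an unselective background closure, and C2 may erode slowly by reversible ring opening.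
- The fallback sets out from chalcone 23, isolated after the acetic acid quench, and comes back at 24.
- Ring closure without stereocontrol (NaOAc, EtOH, reflux) gives the C2-epimeric protected flavanone mixture F1.
- Asymmetric transfer hydrogenation follows, with RuCl[(S,S)-TsDPEN](p-cymene) in HCO2H/Et3N and added DBU.
- Under these conditions the unreacted 2R ketone epimerises by reversible ring opening, so both epimers should funnel into the cis-(2S,4S)-flavan-4-ol F2 (dynamic kinetic resolution, C2 and C4 read by the metal catalyst).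
- A NaHCO3-buffered Dess–Martin oxidation of the C4 alcohol then gives 24.

**Step 2.**
- What may go wrong: facial discrimination in the protonation may be insufficient because the methyl group is small.
- Internal proton return from diisopropylamine, or equilibration towards the trans isomer, may also occur.
- The fallback sets out from lactone 1 and comes back at 6.
- Saponification (KOH), silylation (TBSCl, imidazole) and mild hydrolysis of the silyl ester give (R)-4-(tert-butyldimethylsilyloxy)-3-methylbutanoic acid F3.
- Its mixed pivalic anhydride acylates lithiated (S)-4-benzyloxazolidin-2-one to give the N-acyl oxazolidinone F4.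
- Evans alkylation (NaHMDS, then 2, THF, −78 °C) gives the α-prenylated imide F5. The auxiliary, not the methyl group, decides the face.
- HF·pyridine removes the silyl group. The freed γ-hydroxyl group lactonises onto the imide carbonyl with release of the auxiliary and gives 6.

**Step 9.**
- What may go wrong: iodine may enter at the ring carbon between the two MOM ethers, or the iodine electrophile may attack the trisubstituted alkene.
- The fallback sets out from phenol 15 (and aldehyde 18), needs no halogen, and comes back at chalcone 23.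
- Knoevenagel–Doebner condensation of 18 with malonic acid (pyridine, piperidine) gives (E)-3-[2-methoxy-4-(methoxymethoxy)phenyl]acrylic acid F6.
- 1-Chloro-N,N,2-trimethylprop-1-en-1-amine converts it under neutral conditions into the acid chloride F7.
- Phenol 15 is turned with EtMgBr in toluene into the aryloxymagnesium bromide F8.
- F8 is acylated by F7 at the carbon ortho to the O–Mg bond through a six-membered magnesium template (metal-template ortho-acylation of phenols).
- This gives 23, to which the catalyst of step 12 is then added.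

Further compounds
F1 | step 12 | C2-epimeric mixture of protected flavanone (2RS form of 24) | COc1cc(OCOC)ccc1C1CC(=O)c2c(OCOC)cc(OCOC)c(C[C@@H](CC=C(C)C)[C@@H](C)CO[Si](C)(C)C(C)(C)C)c2O1
F2 | step 12 | (2S,4S)-8-[(2R,3R)-4-(tert-butyldimethylsilyloxy)-3-methyl-2-(3-methylbut-2-en-1-yl)butyl]-2-[2-methoxy-4-(methoxymethoxy)phenyl]-5,7-bis(methoxymethoxy)chroman-4-ol | COc1cc(OCOC)ccc1[C@@H]1C[C@H](O)c2c(OCOC)cc(OCOC)c(C[C@@H](CC=C(C)C)[C@@H](C)CO[Si](C)(C)C(C)(C)C)c2O1
F3 | step 2 | (R)-4-(tert-butyldimethylsilyloxy)-3-methylbutanoic acid | OC(=O)C[C@@H](C)CO[Si](C)(C)C(C)(C)C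
F4 | step 2 | (S)-4-benzyl-3-[(R)-4-(tert-butyldimethylsilyloxy)-3-methylbutanoyl]oxazolidin-2-one | O=C(C[C@@H](C)CO[Si](C)(C)C(C)(C)C)N1[C@@H](Cc2ccccc2)COC1=O
F5 | step 2 | (S)-4-benzyl-3-[(2S,3R)-4-(tert-butyldimethylsilyloxy)-3-methyl-2-(3-methylbut-2-en-1-yl)butanoyl]oxazolidin-2-one | O=C([C@@H](CC=C(C)C)[C@@H](C)CO[Si](C)(C)C(C)(C)C)N1[C@@H](Cc2ccccc2)COC1=O
F6 | step 9 | (E)-3-[2-methoxy-4-(methoxymethoxy)phenyl]acrylic acid | COc1cc(OCOC)ccc1/C=C/C(=O)O
F7 | step 9 | (E)-3-[2-methoxy-4-(methoxymethoxy)phenyl]acryloyl chloride | COc1cc(OCOC)ccc1/C=C/C(=O)Cl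
F8 | step 9 | bromomagnesium phenoxide of 15 | Br[Mg]Oc1cc(OCOC)cc(OCOC)c1C[C@@H](CC=C(C)C)[C@@H](C)CO[Si](C)(C)C(C)(C)C
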